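Both oxygens of ring A are derived from one nitrogen placed at C1. Ring A carries its hydroxyls para to each other (C1–OH, C4–OH), with C1 next to the ether carbon C2 and the bromines on C3 and C5 flanking C4. As a nitro group the nitrogen activates C2 for the diaryl ether-forming substitution. As an amine it lets Fremy's salt oxidise the free para carbon C4, and hydrolysis of the quinone imine converts C1–N into C1=O, so one operation creates both C–O bonds of the bromoquinone. The precursor is 3,5-dibromo-2-(2,3,5-tribromo-4-methoxyphenoxy)aniline, with ring B's C4' oxygen methylated; reduction and demethylation then give the target.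

Key step: step 6

Assumption: the target has no stereocentre and no configurationally stable axis, so it is achiral and no step needs stereocontrol; ring A is numbered C1 (OH), C2 (OAr), C3 (Br), C4 (OH), C5 (Br), C6 (H) and ring B C1' (ether O), C2'/C3'/C5' (Br), C4' (OH), C6' (H).

Step 1
Reactants: 1 2,4-dibromo-6-nitroaniline
Product: 3 1,5-dibromo-2-chloro-3-nitrobenzene, via 2,4-dibromo-6-nitrobenzenediazonium chloride 2 (not isolated)
Conditions: t-BuONO (1.5 equiv), CuCl2 (1.2 equiv), MeCN, 65 °C
Reagents that add atoms: copper(II) chloride, Cl[Cu]Cl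
Why: Sandmeyer chlorination under aprotic alkyl nitrite conditions: the weakly basic amine is diazotised in situ to 2 and copper-mediated electron transfer converts it at once into the aryl radical, which takes chlorine from copper(II) chloride, so the diazonium should not persist long enough for chloride to exchange its activated bromines or nitro group.

Step 2
Reactants: 3 1,5-dibromo-2-chloro-3-nitrobenzene; 4 2,5-dibromobenzene-1,4-diol (2,5-dibromohydroquinone)
Product: 5 2,5-dibromo-4-(2,4-dibromo-6-nitrophenoxy)phenol
Conditions: 4 (3 equiv), K2CO3 (2 equiv), DMF, 90 °C, Ar; excess 4 recovered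
Reagents that add atoms: none
Why: Nucleophilic aromatic substitution by addition–elimination: only the chlorine is ortho to the nitro group (both bromines are meta and inert), and the excess of the symmetrical diol, whose two hydroxyls are equivalent, should hold the reaction at mono-arylation while already supplying the C2' and C5' bromines of ring B.

Step 3
Reactants: 5 2,5-dibromo-4-(2,4-dibromo-6-nitrophenoxy)phenol
Product: 6 2,3,6-tribromo-4-(2,4-dibromo-6-nitrophenoxy)phenol
Conditions: Br2 (1.05 equiv), AcOH, rt
Reagents that add atoms: bromine, BrBr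
Why: Electrophilic aromatic bromination directed by the free hydroxyl: its para position carries the aryloxy group and one ortho position a bromine, so the single open ortho carbon (C3' of ring B) should be brominated, while the remaining ring-B C6'–H is meta to the hydroxyl and ring A is deactivated by its nitro group.

Step 4
Reactants: 6 2,3,6-tribromo-4-(2,4-dibromo-6-nitrophenoxy)phenol
Product: 7 1,5-dibromo-3-nitro-2-(2,3,5-tribromo-4-methoxyphenoxy)benzene
Conditions: MeI (3 equiv), K2CO3 (2 equiv), DMF, rt
Reagents that add atoms: iodomethane, CI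
Why: Williamson O-methylation of the acidic 2,6-dibromophenol, which installs the methyl ether that keeps ring B inert to the oxidant of step 6.

Step 5
Reactants: 7 1,5-dibromo-3-nitro-2-(2,3,5-tribromo-4-methoxyphenoxy)benzene
Product: 8 3,5-dibromo-2-(2,3,5-tribromo-4-methoxyphenoxy)aniline
Conditions: SnCl2·2H2O (5 equiv), conc. HCl, EtOH, 60 °C
Reagents that add atoms: none
Why: Tin(II) chloride reduction of the aromatic nitro group, a method that leaves aryl bromides, the methyl ether and the diaryl ether untouched.

Step 6
Reactants: 8 3,5-dibromo-2-(2,3,5-tribromo-4-methoxyphenoxy)aniline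
Product: 10 3,5-dibromo-2-(2,3,5-tribromo-4-methoxyphenoxy)-1,4-benzoquinone, via quinone monoimine 9 (not isolated)
Conditions: (KSO3)2NO (4 equiv), aq. KH2PO4 (pH ≈ 6)/acetone, 0 °C → rt; then 1 M HCl
Reagents that add atoms: potassium nitrosodisulfonate (Fremy's salt), [K+].[K+].[O]N(S(=O)(=O)[O-])S(=O)(=O)[O-]; water, O
Why: Teuber oxidation of a primary aniline with a free para position: the nitrosodisulfonate radical abstracts an N–H hydrogen, the aminyl radical is trapped at C4 by the oxygen of a second radical, loss of imidodisulfonate gives quinone imine 9, and its C1=NH is hydrolysed to C1=O in the acidic work-up. The closest known reaction type is the Fremy's salt oxidation of aminoarenes such as aminoindoles and aminoquinolines to para-quinones. No ring is closed and no stereocentre is formed; the step makes the C4–O bond (oxygen from the reagent) and the C1–O bond (oxygen from water). Para- over ortho-oxidation is required: the spin density of the aminyl radical is highest at C4, C2 is blocked by the aryloxy group and only C6 remains as a competing ortho site, although the C3 and C5 bromines slow coupling at C4. Ring B cannot be oxidised because its C4' oxygen is methylated, and the weakly acidic buffer keeps the liberated ammonia protonated so that it should not displace the aryloxy group or a bromine from the quinone.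

Step 7
Reactants: 10 3,5-dibromo-2-(2,3,5-tribromo-4-methoxyphenoxy)-1,4-benzoquinone
Product: 11 3,5-dibromo-2-(2,3,5-tribromo-4-methoxyphenoxy)benzene-1,4-diol
Conditions: Na2S2O4 (3 equiv), EtOAc/H2O, rt
Reagents that add atoms: none
Why: Dithionite reduction of a quinone to its hydroquinone, a two-electron transfer that proceeds at neutral pH and leaves the aryl bromides and both ethers intact.

Step 8
Reactants: 11 3,5-dibromo-2-(2,3,5-tribromo-4-methoxyphenoxy)benzene-1,4-diol
Product: 12 3,5-dibromo-2-(2,3,5-tribromo-4-hydroxyphenoxy)benzene-1,4-diol (target)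
Conditions: BBr3 (5 equiv), CH2Cl2, −78 °C → rt, Ar; then H2O
Reagents that add atoms: none
Why: Boron tribromide cleavage of the aryl methyl ether (complexation at oxygen, then bromide attack on the methyl group), which does not break the diaryl ether and whose boron–oxygen bonds are hydrolysed on work-up to release the free hydroxyls.

Compound list
1 | 2,4-dibromo-6-nitroaniline | Nc1c(Br)cc(Br)cc1[N+](=O)[O-] | starting material
2 | 2,4-dibromo-6-nitrobenzenediazonium chloride | N#[N+]c1c(Br)cc(Br)cc1[N+](=O)[O-].[Cl-] | intermediate
3 | 1,5-dibromo-2-chloro-3-nitrobenzene | Clc1c(Br)cc(Br)cc1[N+](=O)[O-] | intermediate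
4 | 2,5-dibromobenzene-1,4-diol | Oc1cc(Br)c(O)cc1Br | starting material
5 | 2,5-dibromo-4-(2,4-dibromo-6-nitrophenoxy)phenol | Oc1cc(Br)c(Oc2c(Br)cc(Br)cc2[N+](=O)[O-])cc1Br | intermediate
6 | 2,3,6-tribromo-4-(2,4-dibromo-6-nitrophenoxy)phenol | Oc1c(Br)cc(Oc2c(Br)cc(Br)cc2[N+](=O)[O-])c(Br)c1Br | intermediate
7 | 1,5-dibromo-3-nitro-2-(2,3,5-tribromo-4-methoxyphenoxy)benzene | COc1c(Br)cc(Oc2c(Br)cc(Br)cc2[N+](=O)[O-])c(Br)c1Br | intermediate
8 | 3,5-dibromo-2-(2,3,5-tribromo-4-methoxyphenoxy)aniline | Nc1cc(Br)cc(Br)c1Oc1cc(Br)c(OC)c(Br)c1Br | intermediate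
9 | 2,6-dibromo-4-imino-3-(2,3,5-tribromo-4-methoxyphenoxy)cyclohexa-2,5-dien-1-one | N=C1C=C(Br)C(=O)C(Br)=C1Oc1cc(Br)c(OC)c(Br)c1Br | intermediate
10 | 3,5-dibromo-2-(2,3,5-tribromo-4-methoxyphenoxy)cyclohexa-2,5-diene-1,4-dione | O=C1C=C(Br)C(=O)C(Br)=C1Oc1cc(Br)c(OC)c(Br)c1Br | intermediate
11 | 3,5-dibromo-2-(2,3,5-tribromo-4-methoxyphenoxy)benzene-1,4-diol | Oc1cc(Br)c(O)c(Br)c1Oc1cc(Br)c(OC)c(Br)c1Br | intermediate
12 | 3,5-dibromo-2-(2,3,5-tribromo-4-hydroxyphenoxy)benzene-1,4-diol | Oc1cc(Br)c(O)c(Br)c1Oc1cc(Br)c(O)c(Br)c1Br | target

Total step count: 8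
Longest linear sequence: 8 steps (1 → 12; compound 4 enters at step 2)

Steps most likely to fail

Step 6. Hydrogen abstraction from the electron-poor amine and radical coupling at the bromine-flanked C4 may be slow. The oxidant could then decompose first, or attack at C6 and substitution of the aryloxy group on the quinone could compete. The fallback sets out from 7 and returns at 10. Partial reduction of 7 with zinc dust and NH4Cl in aqueous THF at 0 °C should stop at N-[3,5-dibromo-2-(2,3,5-tribromo-4-methoxyphenoxy)phenyl]hydroxylamine F1. A Bamberger rearrangement in aqueous H2SO4/MeCN at 60 °C, in which water adds to the para carbon of the cation formed by N–O heterolysis, should give 4-amino-2,6-dibromo-3-(2,3,5-tribromo-4-methoxyphenoxy)phenol F2. Oxidation of this para-aminophenol with FeCl3 in aqueous HCl/MeCN at rt should give quinone imine 9, which hydrolyses to 10. The C4 oxygen is thus introduced by an ionic pathway and only a facile aminophenol oxidation remains.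

Step 2. The diol may be arylated twice, the hydroquinone anion may transfer an electron to the nitroarene, or attack at the crowded chlorine-bearing carbon may be slow. The fallback sets out from 3 and returns at 6. Substitution of 3 with commercial 2-bromo-4-methoxyphenol (K2CO3, DMF, 90 °C), a monophenol that can neither over-arylate nor be oxidised, should give 1,5-dibromo-2-(2-bromo-4-methoxyphenoxy)-3-nitrobenzene F3. BBr3 in CH2Cl2 should then free 3-bromo-4-(2,4-dibromo-6-nitrophenoxy)phenol F4. Bromination with Br2 (2.1 equiv) in AcOH at both carbons ortho to the hydroxyl should lead to 6.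

Step 3. Bromine may attack ipso at the carbon para to the hydroxyl and expel the nitrophenoxide (oxidation to a bromoquinone), or bromination may occur at the wrong ring-B carbon. The fallback sets out from 3 and returns at 7, with ring B fully brominated before the ether is formed.
- Commercial 3-bromo-4-nitrophenol with Br2 (2.1 equiv) in AcOH should give 2,3,6-tribromo-4-nitrophenol F5; its para position carries a nitro group, so no leaving group can be expelled.
- MeI/K2CO3 in DMF should give 1,3,4-tribromo-2-methoxy-5-nitrobenzene F6.
- SnCl2/HCl in EtOH should give 2,3,5-tribromo-4-methoxyaniline F7.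
- NaNO2 in H2SO4/AcOH at 0 °C should give 2,3,5-tribromo-4-methoxybenzenediazonium hydrogensulfate F8, which is hydrolysed in hot aqueous H2SO4 to 2,3,5-tribromo-4-methoxyphenol F9.
- Substitution of the chloride of 3 by F9 (Cs2CO3, DMSO, 100 °C) should give 7 directly, bypassing steps 2–4.

Further compounds
F1 | step 6 | N-[3,5-dibromo-2-(2,3,5-tribromo-4-methoxyphenoxy)phenyl]hydroxylamine | ONc1cc(Br)cc(Br)c1Oc1cc(Br)c(OC)c(Br)c1Br
F2 | step 6 | 4-amino-2,6-dibromo-3-(2,3,5-tribromo-4-methoxyphenoxy)phenol | Nc1cc(Br)c(O)c(Br)c1Oc1cc(Br)c(OC)c(Br)c1Br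
F3 | step 2 | 1,5-dibromo-2-(2-bromo-4-methoxyphenoxy)-3-nitrobenzene | COc1ccc(Oc2c(Br)cc(Br)cc2[N+](=O)[O-])c(Br)c1
F4 | step 2 | 3-bromo-4-(2,4-dibromo-6-nitrophenoxy)phenol | Oc1ccc(Oc2c(Br)cc(Br)cc2[N+](=O)[O-])c(Br)c1
F5 | step 3 | 2,3,6-tribromo-4-nitrophenol | Oc1c(Br)cc([N+](=O)[O-])c(Br)c1Br
F6 | step 3 | 1,3,4-tribromo-2-methoxy-5-nitrobenzene | COc1c(Br)cc([N+](=O)[O-])c(Br)c1Br
F7 | step 3 | 2,3,5-tribromo-4-methoxyaniline | COc1c(Br)cc(N)c(Br)c1Br
F8 | step 3 | 2,3,5-tribromo-4-methoxybenzenediazonium hydrogensulfate | COc1c(Br)cc([N+]#N)c(Br)c1Br.OS(=O)(=O)[O-]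
F9 | step 3 | 2,3,5-tribromo-4-methoxyphenol | COc1c(Br)cc(O)c(Br)c1Br
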